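**Strategy.** The 1,2-dioxane is disconnected at the ring bond C3–C4, between the acetal-type carbon next to O2 and the methyl-bearing carbon. The O1–O2 peroxide bridge, fixed to the quaternary C6 beforehand by invertive perhydrolysis of an enantioenriched oxetane, is used as the tether: a peroxy orthoformate turns C3 into a peroxycarbenium ion, an allylsilane makes C4 its nucleophile, and one Lewis-acid-catalysed Hosomi–Sakurai cyclisation closes the six-membered peroxide ring and sets C4. The precursor is an acyclic tertiary dimethoxymethyl peroxide with a 4-(trimethylsilyl)but-2-enyl arm. Afterwards the C4 vinyl group is cut down to methyl and the C3 methoxy group is replaced by the acetic acid chain.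

Key step: step 10

Remarks on the chemistry:
- Ring numbering used throughout: O1–O2–C3(CH2CO2H)–C4(CH3)–C5–C6(CH3, alkyl).
- In steps 3 and 4 the ligand enantiomer is the one that gives the configuration drawn; the sense follows the established facial models and would be confirmed on the first batch.
- The C3 epimers of 23–30 converge in step 14; the E/Z isomers of 19 and 21 converge in step 10.
- The known weak point is the configuration of C4 relative to C6 in step 10: the two C6 substituents (methyl and a CH2R group) differ little in size, so only a modest bias is expected and the C4 epimer has to be separated.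

Step 1
Reactants: 1 (8-bromooctyl)benzene; 2 N,N-dimethylformamide
Product: 4 9-phenylnonanal, via Grignard reagent 3 (not isolated)
Conditions: Mg, THF, reflux; then 2, 0 °C; aq. HCl
Reagents that add atoms: N,N-dimethylformamide, CN(C)C=O
Why: Grignard formation followed by Bouveault formylation should give the aldehyde extended by one carbon.

Step 2
Reactants: 4 9-phenylnonanal; 5 1-(triphenylphosphoranylidene)propan-2-one
Product: 6 (E)-12-phenyldodec-3-en-2-one
Conditions: toluene, 80 °C
Reagents that add atoms: 1-(triphenylphosphoranylidene)propan-2-one, CC(=O)C=P(c1ccccc1)(c1ccccc1)c1ccccc1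
Why: Wittig olefination with a stabilised ylide should give the E-enone.

Step 3
Reactants: 6 (E)-12-phenyldodec-3-en-2-one; 7 methylmagnesium bromide
Product: 8 (R)-4-methyl-12-phenyldodecan-2-one
Conditions: CuBr·SMe2 (5 mol%), (R)-1-[(S)-2-(diphenylphosphino)ferrocenyl]ethyldicyclohexylphosphine (6 mol%), t-BuOMe, −78 °C; aq. NH4Cl
Reagents that add atoms: methylmagnesium bromide, C[Mg]Br
Why: copper-catalysed enantioselective conjugate addition of the Grignard reagent, in which the chiral ferrocenyl diphosphine–copper complex delivers methyl to one face of the enone, should set the side-chain methyl stereocentre as R.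

Step 4
Reactants: 8 (R)-4-methyl-12-phenyldodecan-2-one; 9 trimethylsulfoxonium iodide
Product: 11 (S)-2-methyl-2-[(2R)-2-methyl-10-phenyldecyl]oxetane, via epoxide 10 (not isolated)
Conditions: 9 (2.5 equiv), NaH, THF; LaLi3(binaphthoxide)3 (5 mol%), tris(2,4,6-trimethoxyphenyl)phosphine oxide (5 mol%), 5 Å MS, rt; then 45 °C
Reagents that add atoms: trimethylsulfoxonium iodide, C[S+](C)(C)=O.[I-]
Why: catalytic asymmetric Corey–Chaykovsky epoxidation of the methyl ketone, in which the chiral lanthanum–lithium binaphthoxide tells methyl from the branched alkyl group and sets the quaternary carbon as S, is followed in the same flask by ring expansion of the epoxide with a second ylide equivalent that does not touch this centre.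

Step 5
Reactants: 11 (S)-2-methyl-2-[(2R)-2-methyl-10-phenyldecyl]oxetane; 12 hydrogen peroxide
Product: 13 (3R,5R)-3-hydroperoxy-3,5-dimethyl-13-phenyltridecan-1-ol
Conditions: anhydrous H2O2 in Et2O, TMSOTf (10 mol%), −78 → 0 °C
Reagents that add atoms: hydrogen peroxide, OO
Why: Lewis-acid-promoted perhydrolysis of the oxetane takes place at the tertiary carbon with inversion (SN2-like opening of the activated ring), so the (S)-oxetane should give the (R)-tertiary hydroperoxide.

Step 6
Reactants: 13 (3R,5R)-3-hydroperoxy-3,5-dimethyl-13-phenyltridecan-1-ol; 14 2-methoxypropene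
Product: 15 (3R,5R)-3-[(2-methoxypropan-2-yl)peroxy]-3,5-dimethyl-13-phenyltridecan-1-ol
Conditions: 14 (1.2 equiv), PPTS (cat.), CH2Cl2, 0 °C
Reagents that add atoms: 2-methoxypropene, COC(C)=C
Why: acid-catalysed peroxyketalisation should be chemoselective because the hydroperoxide is the better nucleophile and its ketal the less acid-labile one, any mixed ketal of the primary alcohol being cleaved again by brief methanolysis.

Step 7
Reactants: 15 (3R,5R)-3-[(2-methoxypropan-2-yl)peroxy]-3,5-dimethyl-13-phenyltridecan-1-ol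
Product: 16 (3R,5R)-3-[(2-methoxypropan-2-yl)peroxy]-3,5-dimethyl-13-phenyltridecanal
Conditions: Dess–Martin periodinane, pyridine, CH2Cl2, 0 °C → rt
Reagents that add atoms: none
Why: buffered Dess–Martin oxidation is mild enough to leave the peroxyketal intact and should give the β-peroxy aldehyde without elimination.

Step 8
Reactants: 16 (3R,5R)-3-[(2-methoxypropan-2-yl)peroxy]-3,5-dimethyl-13-phenyltridecanal; 17 methyltriphenylphosphonium bromide; 18 (iodomethyl)trimethylsilane
Product: 19 {(2Z,5R,7R)-5-[(2-methoxypropan-2-yl)peroxy]-5,7-dimethyl-15-phenylpentadec-2-en-1-yl}trimethylsilane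
Conditions: 17, n-BuLi, THF, 0 °C; 18; n-BuLi, −78 °C; then 16, −78 °C → rt
Reagents that add atoms: methyltriphenylphosphonium bromide, C[P+](c1ccccc1)(c1ccccc1)c1ccccc1.[Br-]; (iodomethyl)trimethylsilane, C[Si](C)(C)CI
Why: Wittig olefination with the non-stabilised β-silyl ylide made in the flask should install the allylsilane, mainly as the Z isomer, at a temperature where addition to the aldehyde outruns enolisation.

Step 9
Reactants: 19 {(2Z,5R,7R)-5-[(2-methoxypropan-2-yl)peroxy]-5,7-dimethyl-15-phenylpentadec-2-en-1-yl}trimethylsilane; 20 trimethyl orthoformate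
Product: 21 {(2Z,5R,7R)-5-[(dimethoxymethyl)peroxy]-5,7-dimethyl-15-phenylpentadec-2-en-1-yl}trimethylsilane
Conditions: 20 (solvent), PPTS (cat.), 0 °C → rt; volatiles removed under reduced pressure; used crude
Reagents that add atoms: trimethyl orthoformate, COC(OC)OC
Why: acid-catalysed acetal exchange, driven by the excess of orthoformate and by removal of 2,2-dimethoxypropane, should swap the peroxyketal for the dimethoxymethyl group while the allylsilane tolerates the weak acid.

Step 10
Reactants: 21 {(2Z,5R,7R)-5-[(dimethoxymethyl)peroxy]-5,7-dimethyl-15-phenylpentadec-2-en-1-yl}trimethylsilane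
Product: 23 (3R,4R,6R)-4-ethenyl-3-methoxy-6-methyl-6-[(2R)-2-methyl-10-phenyldecyl]-1,2-dioxane, via peroxycarbenium ion 22 (not isolated)
Conditions: TMSOTf (0.2 equiv), 2,6-di-tert-butylpyridine (0.3 equiv), CH2Cl2, −78 °C; Et3N quench
Reagents that add atoms: none
Why: The silyl triflate removes one methoxy group of the peroxy orthoformate to give the alkoxy-stabilised peroxycarbenium ion 22, whose carbon (C3) is attacked by the γ-carbon (C4) of the tethered allylsilane, and loss of the silyl group from the β-silyl cation releases the vinyl group and returns the catalyst. The closest known reaction type is the Lewis-acid-mediated Hosomi–Sakurai allylation of peroxycarbenium ions generated from peroxyacetals, including its intramolecular form that gives cyclic peroxides. The 1,2-dioxane closes in a 6-exo mode with respect to the allylsilane double bond and 6-endo with respect to the O=C+ bond, through a chair transition state with the propenyl unit pseudo-equatorial. C4 is set relative to the preset C6 by the chair that keeps the branched 2-methyl-10-phenyldecyl group equatorial and the C6 methyl axial, which puts the new vinyl group cis to the long chain, whereas C3 (methoxy, axial by the anomeric effect) is a temporary centre that is erased in step 14. The step needs ionisation of a C–OMe and not the C–OO bond (secured by the higher Lewis basicity of methoxy and the alkoxy stabilisation of the cation), closure to the six- and not the eight-membered ring (secured by the β-silicon effect and ring size) and face selectivity at C4; the last is biased only modestly by the two C6 substituents, so the C4 epimer is expected as by-product and is removed by chromatography at this stage.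

Step 11
Reactants: 23 (3R,4R,6R)-4-ethenyl-3-methoxy-6-methyl-6-[(2R)-2-methyl-10-phenyldecyl]-1,2-dioxane; 24 ozone
Product: 26 (3R,4R,6R)-3-methoxy-6-methyl-6-[(2R)-2-methyl-10-phenyldecyl]-1,2-dioxane-4-carbaldehyde, via ozonide 25 (not isolated)
Conditions: O3, CH2Cl2, −78 °C; then Me2S, −78 °C → rt
Reagents that add atoms: ozone, [O-][O+]=O
Why: ozonolysis with reductive work-up should cleave only the vinyl group, since dialkyl peroxides and peroxyacetals are inert to ozone and to dimethyl sulfide.

Step 12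
Reactants: 26 (3R,4R,6R)-3-methoxy-6-methyl-6-[(2R)-2-methyl-10-phenyldecyl]-1,2-dioxane-4-carbaldehyde; 27 4-methylbenzenesulfonohydrazide
Product: 28 N'-[(E)-{(3R,4R,6R)-3-methoxy-6-methyl-6-[(2R)-2-methyl-10-phenyldecyl]-1,2-dioxan-4-yl}methylidene]-4-methylbenzenesulfonohydrazide
Conditions: MeOH, rt
Reagents that add atoms: 4-methylbenzenesulfonohydrazide, Cc1ccc(cc1)S(=O)(=O)NN
Why: condensation under near-neutral conditions should give the tosylhydrazone without epimerising C4, methanol as solvent making any exchange at the methyl peroxyacetal degenerate.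

Step 13
Reactants: 28 N'-[(E)-{(3R,4R,6R)-3-methoxy-6-methyl-6-[(2R)-2-methyl-10-phenyldecyl]-1,2-dioxan-4-yl}methylidene]-4-methylbenzenesulfonohydrazide
Product: 30 (3R,4S,6R)-3-methoxy-4,6-dimethyl-6-[(2R)-2-methyl-10-phenyldecyl]-1,2-dioxane, via hydrazinylborane 29 (not isolated)
Conditions: catecholborane, CHCl3, 0 °C; then NaOAc·3H2O, reflux
Reagents that add atoms: none
Why: hydroboration of the C=N bond followed by base-induced loss of sulfinate and of dinitrogen from the diazene (tosylhydrazone deoxygenation) should turn the formyl group into the C4 methyl group under conditions too mild to reduce the O–O bond.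

Step 14
Reactants: 30 (3R,4S,6R)-3-methoxy-4,6-dimethyl-6-[(2R)-2-methyl-10-phenyldecyl]-1,2-dioxane; 31 tert-butyl[(1-methoxyethenyl)oxy]dimethylsilane
Product: 33 methyl 2-{(3S,4S,6R)-4,6-dimethyl-6-[(2R)-2-methyl-10-phenyldecyl]-1,2-dioxan-3-yl}acetate, via cyclic peroxycarbenium ion 32 (not isolated)
Conditions: TiCl4 (1.1 equiv), 31 (2 equiv), CH2Cl2, −78 °C
Reagents that add atoms: tert-butyl[(1-methoxyethenyl)oxy]dimethylsilane, C=C(OC)O[Si](C)(C)C(C)(C)C
Why: Mukaiyama-type addition of the silyl ketene acetal to the cyclic peroxycarbenium ion should occur by axial attack on the half-chair that keeps the C4 methyl and the C6 alkyl chain pseudo-equatorial, placing the acetate chain cis to the C4 methyl and setting C3 as S.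

Step 15
Reactants: 33 methyl 2-{(3S,4S,6R)-4,6-dimethyl-6-[(2R)-2-methyl-10-phenyldecyl]-1,2-dioxan-3-yl}acetate; 34 lithium hydroxide
Product: 35 2-{(3S,4S,6R)-4,6-dimethyl-6-[(2R)-2-methyl-10-phenyldecyl]-1,2-dioxan-3-yl}acetic acid
Conditions: LiOH, THF/H2O, 0 °C; then dilute HCl
Reagents that add atoms: lithium hydroxide, [Li+].[OH-]
Why: saponification at low temperature, where ester hydrolysis outruns base-induced fragmentation of the β-peroxy ester, followed by acidification should give the acid.

**Compound list**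

1 | (8-bromooctyl)benzene | BrCCCCCCCCc1ccccc1 | starting material
2 | N,N-dimethylformamide | CN(C)C=O | starting material
3 | (8-phenyloctyl)magnesium bromide | Br[Mg]CCCCCCCCc1ccccc1 | intermediate
4 | 9-phenylnonanal | O=CCCCCCCCCc1ccccc1 | intermediate
5 | 1-(triphenylphosphoranylidene)propan-2-one | CC(=O)C=P(c1ccccc1)(c1ccccc1)c1ccccc1 | starting material
6 | (E)-12-phenyldodec-3-en-2-one | CC(=O)/C=C/CCCCCCCCc1ccccc1 | intermediate
7 | methylmagnesium bromide | C[Mg]Br | starting material
8 | (R)-4-methyl-12-phenyldodecan-2-one | C[C@H](CCCCCCCCc1ccccc1)CC(C)=O | intermediate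
9 | trimethylsulfoxonium iodide | C[S+](C)(C)=O.[I-] | starting material
10 | (S)-2-methyl-2-[(2R)-2-methyl-10-phenyldecyl]oxirane | C[C@H](CCCCCCCCc1ccccc1)C[C@@]1(C)CO1 | intermediate
11 | (S)-2-methyl-2-[(2R)-2-methyl-10-phenyldecyl]oxetane | C[C@H](CCCCCCCCc1ccccc1)C[C@@]1(C)CCO1 | intermediate
12 | hydrogen peroxide | OO | starting material
13 | (3R,5R)-3-hydroperoxy-3,5-dimethyl-13-phenyltridecan-1-ol | C[C@H](CCCCCCCCc1ccccc1)C[C@](OO)(C)CCO | intermediate
14 | 2-methoxypropene | COC(C)=C | starting material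
15 | (3R,5R)-3-[(2-methoxypropan-2-yl)peroxy]-3,5-dimethyl-13-phenyltridecan-1-ol | C[C@H](CCCCCCCCc1ccccc1)C[C@](OOC(C)(C)OC)(C)CCO | intermediate
16 | (3R,5R)-3-[(2-methoxypropan-2-yl)peroxy]-3,5-dimethyl-13-phenyltridecanal | C[C@H](CCCCCCCCc1ccccc1)C[C@](OOC(C)(C)OC)(C)CC=O | intermediate
17 | methyltriphenylphosphonium bromide | C[P+](c1ccccc1)(c1ccccc1)c1ccccc1.[Br-] | starting material
18 | (iodomethyl)trimethylsilane | C[Si](C)(C)CI | starting material
19 | {(2Z,5R,7R)-5-[(2-methoxypropan-2-yl)peroxy]-5,7-dimethyl-15-phenylpentadec-2-en-1-yl}trimethylsilane | C[C@H](CCCCCCCCc1ccccc1)C[C@](OOC(C)(C)OC)(C)C/C=C\C[Si](C)(C)C | intermediate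
20 | trimethyl orthoformate | COC(OC)OC | starting material
21 | {(2Z,5R,7R)-5-[(dimethoxymethyl)peroxy]-5,7-dimethyl-15-phenylpentadec-2-en-1-yl}trimethylsilane | C[C@H](CCCCCCCCc1ccccc1)C[C@](OOC(OC)OC)(C)C/C=C\C[Si](C)(C)C | intermediate
22 | methoxy-stabilised peroxycarbenium triflate from 21 (C3 cation, allylsilane arm intact) | C[C@H](CCCCCCCCc1ccccc1)C[C@](OOC=[O+]C)(C)C/C=C\C[Si](C)(C)C.[O-]S(=O)(=O)C(F)(F)F | intermediate
23 | (3R,4R,6R)-4-ethenyl-3-methoxy-6-methyl-6-[(2R)-2-methyl-10-phenyldecyl]-1,2-dioxane | C[C@H](CCCCCCCCc1ccccc1)C[C@]1(C)C[C@H](C=C)[C@H](OC)OO1 | intermediate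
24 | ozone | [O-][O+]=O | starting material
25 | 1,2,4-trioxolane (secondary ozonide) of the vinyl group of 23 | C[C@H](CCCCCCCCc1ccccc1)C[C@]1(C)C[C@H](C2OCOO2)[C@H](OC)OO1 | intermediate
26 | (3R,4R,6R)-3-methoxy-6-methyl-6-[(2R)-2-methyl-10-phenyldecyl]-1,2-dioxane-4-carbaldehyde | C[C@H](CCCCCCCCc1ccccc1)C[C@]1(C)C[C@H](C=O)[C@H](OC)OO1 | intermediate
27 | 4-methylbenzenesulfonohydrazide | Cc1ccc(cc1)S(=O)(=O)NN | starting material
28 | (E)-tosylhydrazone of 26 | C[C@H](CCCCCCCCc1ccccc1)C[C@]1(C)C[C@H](/C=N/NS(=O)(=O)c2ccc(C)cc2)[C@H](OC)OO1 | intermediate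
29 | N-(1,3,2-benzodioxaborol-2-yl)-N-(dioxan-4-ylmethyl)-N'-tosylhydrazine from 28 | C[C@H](CCCCCCCCc1ccccc1)C[C@]1(C)C[C@H](CN(NS(=O)(=O)c2ccc(C)cc2)B2Oc3ccccc3O2)[C@H](OC)OO1 | intermediate
30 | (3R,4S,6R)-3-methoxy-4,6-dimethyl-6-[(2R)-2-methyl-10-phenyldecyl]-1,2-dioxane | C[C@H](CCCCCCCCc1ccccc1)C[C@]1(C)C[C@H](C)[C@H](OC)OO1 | intermediate
31 | tert-butyl[(1-methoxyethenyl)oxy]dimethylsilane | C=C(OC)O[Si](C)(C)C(C)(C)C | starting material
32 | cyclic peroxycarbenium ion from 30 (C3=O2 cation, methoxytetrachlorotitanate counter-ion) | C[C@H](CCCCCCCCc1ccccc1)C[C@]1(C)C[C@H](C)C=[O+]O1.CO[Ti-](Cl)(Cl)(Cl)Cl | intermediate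
33 | methyl 2-{(3S,4S,6R)-4,6-dimethyl-6-[(2R)-2-methyl-10-phenyldecyl]-1,2-dioxan-3-yl}acetate | C[C@H](CCCCCCCCc1ccccc1)C[C@]1(C)C[C@H](C)[C@H](CC(=O)OC)OO1 | intermediate
34 | lithium hydroxide | [Li+].[OH-] | starting material
35 | 2-{(3S,4S,6R)-4,6-dimethyl-6-[(2R)-2-methyl-10-phenyldecyl]-1,2-dioxan-3-yl}acetic acid | C[C@H](CCCCCCCCc1ccccc1)C[C@]1(C)C[C@H](C)[C@H](CC(=O)O)OO1 | target

**Step count and risks**

Total steps: 15. Longest linear sequence: 15 (the route is fully linear).

The three steps most likely to fail: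

1. Step 10 (key step). The two chair transition states differ only in which C6 substituent is axial, so face discrimination at C4 may be poor; ionisation may also occur with loss of the peroxide instead of methoxide. The fallback gives up the C3–C4 closure and builds C4 from the chiral pool before a ring closure at the O2–C3 bond. It sets out from ketone 8. KN(SiMe3)2 and PhNTf2 (THF, −78 °C) should give the kinetic enol triflate (R)-4-methyl-12-phenyldodec-1-en-2-yl trifluoromethanesulfonate F1. Negishi coupling with the zinc reagent from (R)-tert-butyl(3-iodo-2-methylpropoxy)dimethylsilane (Zn, then Pd(PPh3)4, THF) should give tert-butyl{[(2S,6R)-2,6-dimethyl-4-methylidene-14-phenyltetradecyl]oxy}dimethylsilane F2. Isayama–Mukaiyama hydroperoxysilylation (Co(acac)2, O2, Et3SiH) should give the tertiary silyl peroxide tert-butyldimethyl{[(2S,4R,6R)-2,4,6-trimethyl-14-phenyl-4-(triethylsilylperoxy)tetradecyl]oxy}silane F3 together with its epimer at the peroxide carbon. TBAF should free (2S,4R,6R)-4-hydroperoxy-2,4,6-trimethyl-14-phenyltetradecan-1-ol F4. TEMPO/PhI(OAc)2 should oxidise the primary alcohol, and the hydroperoxy aldehyde closes to (4S,6R)-4,6-dimethyl-6-[(2R)-2-methyl-10-phenyldecyl]-1,2-dioxan-3-ol F5. MeOH/PPTS then gives the methyl peroxyacetal; the C6 epimer is removed by chromatography and the route is rejoined at 30.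

2. Step 8. The basic ylide may enolise the β-peroxy aldehyde and expel the peroxide by β-elimination, or attack the O–O bond. The fallback reverses the polarity of the olefination so that no enolisable β-peroxy carbonyl meets a base. It sets out from alcohol 15. Mitsunobu reaction with 1-phenyl-1H-tetrazole-5-thiol (PPh3, DIAD) should give 5-({(3R,5R)-3-[(2-methoxypropan-2-yl)peroxy]-3,5-dimethyl-13-phenyltridecyl}sulfanyl)-1-phenyl-1H-tetrazole F6. mCPBA/NaHCO3 should give the corresponding sulfone 5-({(3R,5R)-3-[(2-methoxypropan-2-yl)peroxy]-3,5-dimethyl-13-phenyltridecyl}sulfonyl)-1-phenyl-1H-tetrazole F7. Julia–Kocienski olefination (KN(SiMe3)2, then freshly prepared (trimethylsilyl)acetaldehyde, −78 °C) should give {(2E,5R,7R)-5-[(2-methoxypropan-2-yl)peroxy]-5,7-dimethyl-15-phenylpentadec-2-en-1-yl}trimethylsilane F8. The conditions of step 9 convert it into {(2E,5R,7R)-5-[(dimethoxymethyl)peroxy]-5,7-dimethyl-15-phenylpentadec-2-en-1-yl}trimethylsilane F9, and the conditions of step 10 bring the route back at 23.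

3. Step 13. The borane may attack the peroxyacetal or the O–O bond, and warming with acetate may epimerise C4 or cause β-elimination of the peroxide. The fallback removes the oxygen by a radical path. It sets out from aldehyde 26. NaBH4 (MeOH, 0 °C) should give {(3R,4R,6R)-3-methoxy-6-methyl-6-[(2R)-2-methyl-10-phenyldecyl]-1,2-dioxan-4-yl}methanol F10. I2, PPh3 and imidazole should give (3R,4S,6R)-4-(iodomethyl)-3-methoxy-6-methyl-6-[(2R)-2-methyl-10-phenyldecyl]-1,2-dioxane F11. Bu3SnH with Et3B/air at room temperature reduces the primary iodide; the exocyclic radical cannot reach the O–O bond in a favourable geometry, and the route is rejoined at 30.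

Further compounds

F1 | step 10 | (R)-4-methyl-12-phenyldodec-1-en-2-yl trifluoromethanesulfonate | C[C@H](CCCCCCCCc1ccccc1)CC(=C)OS(=O)(=O)C(F)(F)F
F2 | step 10 | tert-butyl{[(2S,6R)-2,6-dimethyl-4-methylidene-14-phenyltetradecyl]oxy}dimethylsilane | C[C@H](CCCCCCCCc1ccccc1)CC(=C)C[C@H](C)CO[Si](C)(C)C(C)(C)C
F3 | step 10 | tert-butyldimethyl{[(2S,4R,6R)-2,4,6-trimethyl-14-phenyl-4-(triethylsilylperoxy)tetradecyl]oxy}silane | C[C@H](CCCCCCCCc1ccccc1)C[C@](OO[Si](CC)(CC)CC)(C)C[C@H](C)CO[Si](C)(C)C(C)(C)C
F4 | step 10 | (2S,4R,6R)-4-hydroperoxy-2,4,6-trimethyl-14-phenyltetradecan-1-ol | C[C@H](CCCCCCCCc1ccccc1)C[C@](OO)(C)C[C@H](C)CO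
F5 | step 10 | (4S,6R)-4,6-dimethyl-6-[(2R)-2-methyl-10-phenyldecyl]-1,2-dioxan-3-ol | C[C@H](CCCCCCCCc1ccccc1)C[C@]1(C)C[C@H](C)C(O)OO1
F6 | step 8 | 5-({(3R,5R)-3-[(2-methoxypropan-2-yl)peroxy]-3,5-dimethyl-13-phenyltridecyl}sulfanyl)-1-phenyl-1H-tetrazole | C[C@H](CCCCCCCCc1ccccc1)C[C@](OOC(C)(C)OC)(C)CCSc1nnnn1-c1ccccc1
F7 | step 8 | 5-({(3R,5R)-3-[(2-methoxypropan-2-yl)peroxy]-3,5-dimethyl-13-phenyltridecyl}sulfonyl)-1-phenyl-1H-tetrazole | C[C@H](CCCCCCCCc1ccccc1)C[C@](OOC(C)(C)OC)(C)CCS(=O)(=O)c1nnnn1-c1ccccc1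
F8 | step 8 | {(2E,5R,7R)-5-[(2-methoxypropan-2-yl)peroxy]-5,7-dimethyl-15-phenylpentadec-2-en-1-yl}trimethylsilane | C[C@H](CCCCCCCCc1ccccc1)C[C@](OOC(C)(C)OC)(C)C/C=C/C[Si](C)(C)C
F9 | step 8 | {(2E,5R,7R)-5-[(dimethoxymethyl)peroxy]-5,7-dimethyl-15-phenylpentadec-2-en-1-yl}trimethylsilane | C[C@H](CCCCCCCCc1ccccc1)C[C@](OOC(OC)OC)(C)C/C=C/C[Si](C)(C)C
F10 | step 13 | {(3R,4R,6R)-3-methoxy-6-methyl-6-[(2R)-2-methyl-10-phenyldecyl]-1,2-dioxan-4-yl}methanol | C[C@H](CCCCCCCCc1ccccc1)C[C@]1(C)C[C@H](CO)[C@H](OC)OO1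
F11 | step 13 | (3R,4S,6R)-4-(iodomethyl)-3-methoxy-6-methyl-6-[(2R)-2-methyl-10-phenyldecyl]-1,2-dioxane | C[C@H](CCCCCCCCc1ccccc1)C[C@]1(C)C[C@H](CI)[C@H](OC)OO1
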